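**Retrosynthetic overview**

1. Locants (target): C1 = ring CH–OAc; C2 = ring CH2; C3 = CH(CH3); C4 and C6 = cyclopropane ring-fusion carbons (C5 = its CH2); C7 and C8 = α- and β-carbons of the butenolide (C9 = OCH2, C10 = C=O); C11 = ring CH carrying the side chain C12(H)(CH3)–C13–C14–C15–C16. Last events: Schenck ene reaction on the C15=C16 alkene of acetate 18 ⇐ alcohol 17 ⇐ ketone 16 (C1=O).
2. Enabling feature: in the cyclooctene ring the oxygenated carbon C1 is bonded to C11, which is allylic to the butenolide double bond C7=C8, and C7 is at once the lactone α-carbon and a ring carbon (C1–C11–C8=C7). This is the product pattern of a 1,3-acyl shift, so C1 can be moved back from C11 to C7.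
3. Key disconnection (bond C1–C11, eight-membered ring): 16 ⇐ spiro β-keto lactone 14. In 14, C1–C7 is a temporary bond closing a six-membered ring (C1, C2, C3, C4, C6, C7) and C7 is a sacrificial quaternary stereocentre. A photochemical 1,3-acyl shift expands six to eight, moves C8=C11 to C7=C8 and transfers chirality from C7 to C11.
4. 14 ⇐ Conia-ene closure of the γ-lactone (bond C7–C8) in propargyl β-keto ester 13 ⇐ β-keto ester 7 + propargylic alcohol 12 (from (R)-citronellal, which supplies C12).
5. 7 ⇐ carbomethoxylation and cuprate addition on cyclopropane-fused cyclohexenone 5 ⇐ enantioselective desymmetrisation of meso epoxide 3 ⇐ cyclohexa-1,4-diene. Ring order: cyclopropane on the six-membered carbocycle, spiro γ-lactone, eight-membered ring by expansion.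

Key step: step 11

Assumption: the cis ring fusions, the configuration (1R,3R,4S,6S,11S,12R in the locants above) and the (E) side-chain alkene are read from the given structure; compounds 1 and 8 and all reagents, including the chiral diamine of step 3, are taken as commercial.

Remark: 7 and 13 are drawn as keto forms without configuration at C7, which is epimerisable and becomes defined only in step 10.

**Step 1**
Reactants: 1 cyclohexa-1,4-diene
Product: 2 cis-bicyclo[4.1.0]hept-3-ene (meso)
Conditions: Et2Zn, CH2I2, CH2Cl2, 0 °C to rt (1 in threefold excess)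
Reagents that add atoms: diiodomethane, ICI
Why: Simmons–Smith cyclopropanation, in which stereospecific syn addition of the zinc carbenoid gives the cis-fused ring, and the excess of diene should hold the reaction at the meso mono-adduct.

**Step 2**
Reactants: 2 cis-bicyclo[4.1.0]hept-3-ene
Product: 3 meso anti-3,4-epoxy-cis-bicyclo[4.1.0]heptane (epoxide oxygen on the face opposite to the cyclopropane CH2)
Conditions: mCPBA, CH2Cl2, 0 °C
Reagents that add atoms: 3-chloroperoxybenzoic acid, OOC(=O)c1cccc(Cl)c1
Why: Prilezhaev epoxidation should occur on the face opposite to the cyclopropane CH2 to give the meso anti epoxide; any syn epoxide is removed because it would lead into the enantiomeric series in step 3.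

**Step 3**
Reactants: 3 meso anti-3,4-epoxy-cis-bicyclo[4.1.0]heptane
Product: 4 (1R,3R,6R)-bicyclo[4.1.0]hept-4-en-3-ol (hydroxyl anti to the cyclopropane CH2)
Conditions: LiN(i-Pr)2 (2 equiv), (1S,3R,4R)-3-(pyrrolidin-1-ylmethyl)-2-azabicyclo[2.2.1]heptane (5 mol%), DBU, THF, 0 °C to rt
Reagents that add atoms: none
Why: Enantioselective base-promoted isomerisation of a meso epoxide to an allylic alcohol (syn β-elimination by a chiral lithium amide that LiN(i-Pr)2 regenerates), in which the choice between the two enantiotopic CH2 groups flanking the epoxide fixes the absolute configuration of the cyclopropane carbons; the diamine enantiomer is the one that converts cyclohexene oxide into (R)-cyclohex-2-en-1-ol and by analogy should give the (3R) alcohol.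

**Step 4**
Reactants: 4 (1R,3R,6R)-bicyclo[4.1.0]hept-4-en-3-ol
Product: 5 (1R,6R)-bicyclo[4.1.0]hept-4-en-3-one
Conditions: MnO2, CH2Cl2, rt
Reagents that add atoms: none
Why: Neutral allylic-alcohol oxidation gives the enone without base, which matters because enolisation of 5 toward the cyclopropane would create a norcaradiene that opens to a cycloheptatriene.

**Step 5**
Reactants: 5 (1R,6R)-bicyclo[4.1.0]hept-4-en-3-one
Product: 6 (1R,5R,6S)-5-methylbicyclo[4.1.0]heptan-3-one
Conditions: Me2CuLi (from CuI and MeLi), Et2O, −78 °C; aqueous work-up
Reagents that add atoms: lithium dimethylcuprate, [Li+].C[Cu-]C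
Why: Conjugate addition of the cuprate should deliver the methyl group to the β-carbon from the face opposite to the cyclopropane CH2 on the neighbouring ring-fusion carbon, which sets C3 trans to that CH2, and saturating C2–C3 here removes any later risk of a norcaradiene-type dienolate.

**Step 6**
Reactants: 6 (1R,5R,6S)-5-methylbicyclo[4.1.0]heptan-3-one
Product: 7 methyl (1S,5R,6S)-5-methyl-3-oxobicyclo[4.1.0]heptane-2-carboxylate (C2 epimers and enol)
Conditions: NaH, (MeO)2CO, THF, reflux; then dilute HCl
Reagents that add atoms: dimethyl carbonate, COC(=O)OC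
Why: Claisen-type C-carbomethoxylation under thermodynamic control (product held as its sodium enolate) should take place at the α-carbon next to the cyclopropane (enolate conjugated with the three-membered ring, ester eclipsing only a ring-fusion C–H) and not at the α-carbon flanked by the methyl-bearing carbon, as 3-methylcyclohexanone acylates away from its methyl group; a minor regioisomer would be removed by chromatography.

**Step 7**
Reactants: 8 (R)-citronellal, (3R)-3,7-dimethyloct-6-enal
Product: 10 (3R)-3,7-dimethyloct-6-en-1-yne, via alkenyl nonaflate 9 (not isolated)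
Conditions: n-C4F9SO2F, phosphazene base P2-Et (2.5 equiv), DMF, −20 °C to rt
Reagents that add atoms: nonafluorobutane-1-sulfonyl fluoride, FS(=O)(=O)C(F)(F)C(F)(F)C(F)(F)C(F)(F)F (its atoms are present in intermediate 9 only)
Why: One-pot conversion of an enolisable aldehyde into the terminal alkyne of the same carbon count, by O-sulfonylation of the enolate to alk-1-enyl nonaflate 9 and base-induced β-elimination; the stereocentre is not involved and the acetylide formed in the basic medium protects the product against alkyne–allene isomerisation.

**Step 8**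
Reactants: 10 (3R)-3,7-dimethyloct-6-en-1-yne
Product: 12 (4R)-4,8-dimethylnon-7-en-2-yn-1-ol, via lithium acetylide 11 (not isolated)
Conditions: n-BuLi, THF, −78 °C; (CH2O)n, −78 °C to rt
Reagents that add atoms: n-butyllithium, [Li]CCCC (lithium present in intermediate 11 only); formaldehyde from paraformaldehyde, C=O
Why: Deprotonation of the terminal alkyne and 1,2-addition of the acetylide to formaldehyde (hydroxymethylation) leave the stereocentre untouched.

**Step 9**
Reactants: 7 methyl (1S,5R,6S)-5-methyl-3-oxobicyclo[4.1.0]heptane-2-carboxylate; 12 (4R)-4,8-dimethylnon-7-en-2-yn-1-ol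
Product: 13 (4R)-4,8-dimethylnon-7-en-2-yn-1-yl (1S,5R,6S)-5-methyl-3-oxobicyclo[4.1.0]heptane-2-carboxylate (C2 epimers and enol)
Conditions: DMAP (cat.), toluene, reflux, 4 Å molecular sieves
Reagents that add atoms: none
Why: DMAP-catalysed transesterification of a β-keto ester (acylketene pathway) is driven by removal of methanol and touches no fixed stereocentre.

**Step 10**
Reactants: 13 propargyl β-keto ester
Product: 14 (1S,2R,5R,6S)-4'-[(1Z,2R)-2,6-dimethylhept-5-en-1-ylidene]-5-methylspiro[bicyclo[4.1.0]heptane-2,3'-oxolane]-2',3-dione (spiro carbon = C7; alkylidene carbon C8 on the ring face opposite to the cyclopropane CH2 and cis to the C3 methyl; side chain cis to the lactone OCH2)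
Conditions: In(NTf2)3 (5 mol%), toluene, 80 °C
Reagents that add atoms: none
Why: Conia-ene cycloisomerisation (5-exo-dig): the chelated indium enolate adds syn across the alkyne and protodemetalation with retention leaves H-11 cis to the new C7–C8 bond, i.e. the (Z)-alkylidene with the side chain remote from the quaternary carbon (also the thermodynamically preferred isomer), while C8 should reach the enolate face anti to the cyclopropane CH2 and so set the spiro centre C7.

**Step 11**
Reactants: 14 spiro β-keto lactone
Product: 16 tricyclic keto butenolide (C1 ketone; 3R,4S,6S,11S,12R), via acyl–allyl biradical 15 (not isolated)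
Conditions: hν (300 nm, Pyrex filter), degassed benzene (0.01 M), 15 °C, to the photostationary state; recovered 14 re-irradiated; neutral work-up
Reagents that add atoms: none
Why: Direct n→π* excitation of the ketone in 14 leads to α-cleavage of the C1–C7 bond to the quaternary spiro carbon, giving singlet biradical 15 whose allyl part (C7–C8–C11) is further stabilised by the lactone carbonyl, and the acyl carbon recombines with the distal terminus C11; this is a photochemical 1,3-acyl shift of a β,γ-unsaturated ketone, the known two-carbon ring expansion of 2-alkenylcycloalkanones. The cyclooctene ring is closed by C1–C11 recombination of the tethered radical pair (six-membered ring expanded to eight, the temporary C1–C7 bond being the one cleaved), and the double bond moves from C8=C11 to C7=C8, which creates the tetrasubstituted butenolide with the cis ring geometry enforced by the lactone. The new stereocentre C11 is set by suprafacial transfer: the acyl group, held by the C2–C3–C4–C6 tether on the face of the lactone plane from which it departs, arrives on the same face of C11, so the (Z) geometry of the alkylidene (H cis to C7) and the configuration of the sacrificial centre C7 together translate into (11S). The step needs recombination at C11 and not back at C7 (favoured by relief of the congested quaternary centre and by conjugation of the new alkene with the lactone carbonyl), a 1,3-shift and not an oxa-di-π-methane rearrangement (direct irradiation, no triplet sensitiser), and cage recombination faster than decarbonylation (primary-alkyl acyl radical at or below room temperature). Product 16 is kept neutral and reduced without delay because C11–H is α to the ketone and γ to the lactone carbonyl.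

**Step 12**
Reactants: 16 tricyclic keto butenolide
Product: 17 alcohol (1R,3R,4S,6S,11S,12R; OH at C1 cis to the side chain at C11)
Conditions: LiBH(s-Bu)3, THF, −78 °C; aqueous work-up
Reagents that add atoms: none
Why: Reduction by a bulky trialkylborohydride at low temperature is chemoselective for the ketone over the hindered tetrasubstituted butenolide, and hydride is expected to approach C1 anti to the large side chain on the adjacent C11 (steric approach control), giving the (1R) alcohol without epimerisation at C11.

**Step 13**
Reactants: 17 alcohol
Product: 18 acetate (1R,3R,4S,6S,11S,12R; 6-methylhept-5-en-2-yl side chain)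
Conditions: Ac2O, pyridine, DMAP (cat.), CH2Cl2, 0 °C to rt
Reagents that add atoms: acetic anhydride, CC(=O)OC(C)=O
Why: DMAP-catalysed acylation of the secondary alcohol proceeds with retention at C1.

**Step 14**
Reactants: 18 acetate
Product: 19 target hydroperoxide (C14=C15 (E), C16(CH3)2–OOH)
Conditions: O2, hν (visible), tetraphenylporphyrin (cat.), CH2Cl2, −20 °C; chromatography
Reagents that add atoms: dioxygen, O=O
Why: Schenck ene reaction of singlet oxygen with the electron-rich trisubstituted side-chain alkene (the electron-poor butenolide alkene should be inert): oxygen adds at C16 with abstraction of a C14 hydrogen and shift of the double bond to C14=C15 (E), forming the tertiary hydroperoxide without a new stereocentre; the secondary hydroperoxide from abstraction of a methyl hydrogen is the expected co-product and is separated.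

**Compound list**

1 | cyclohexa-1,4-diene | C1=CCC=CC1 | starting material
2 | cis-bicyclo[4.1.0]hept-3-ene (meso) | C1=CC[C@@H]2C[C@@H]2C1 | intermediate
3 | meso anti-3,4-epoxy-cis-bicyclo[4.1.0]heptane | C1[C@H]2O[C@H]2C[C@@H]3C[C@@H]31 | intermediate
4 | (1R,3R,6R)-bicyclo[4.1.0]hept-4-en-3-ol | O[C@H]1C=C[C@@H]2C[C@@H]2C1 | intermediate
5 | (1R,6R)-bicyclo[4.1.0]hept-4-en-3-one | O=C1C=C[C@@H]2C[C@@H]2C1 | intermediate
6 | (1R,5R,6S)-5-methylbicyclo[4.1.0]heptan-3-one | O=C1C[C@@H](C)[C@@H]2C[C@@H]2C1 | intermediate
7 | methyl (1S,5R,6S)-5-methyl-3-oxobicyclo[4.1.0]heptane-2-carboxylate (C2 epimers and enol) | O=C1C[C@@H](C)[C@@H]2C[C@@H]2C1C(=O)OC | intermediate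
8 | (R)-citronellal, (3R)-3,7-dimethyloct-6-enal | O=CC[C@H](C)CCC=C(C)C | starting material
9 | (3R)-3,7-dimethylocta-1,6-dien-1-yl nonafluorobutane-1-sulfonate (E/Z mixture) | FC(F)(F)C(F)(F)C(F)(F)C(F)(F)S(=O)(=O)OC=C[C@H](C)CCC=C(C)C | intermediate
10 | (3R)-3,7-dimethyloct-6-en-1-yne | C#C[C@H](C)CCC=C(C)C | intermediate
11 | lithium (3R)-3,7-dimethyloct-6-en-1-yn-1-ide | [Li]C#C[C@H](C)CCC=C(C)C | intermediate
12 | (4R)-4,8-dimethylnon-7-en-2-yn-1-ol | OCC#C[C@H](C)CCC=C(C)C | intermediate
13 | (4R)-4,8-dimethylnon-7-en-2-yn-1-yl (1S,5R,6S)-5-methyl-3-oxobicyclo[4.1.0]heptane-2-carboxylate (C2 epimers and enol) | O=C1C[C@@H](C)[C@@H]2C[C@@H]2C1C(=O)OCC#C[C@H](C)CCC=C(C)C | intermediate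
14 | (1S,2R,5R,6S)-4'-[(1Z,2R)-2,6-dimethylhept-5-en-1-ylidene]-5-methylspiro[bicyclo[4.1.0]heptane-2,3'-oxolane]-2',3-dione | O=C1C[C@@H](C)[C@@H]2C[C@@H]2[C@]13C(=O)OC/C3=C\[C@H](C)CCC=C(C)C | intermediate
15 | acyl–allyl singlet biradical from α-cleavage of 14 (acyl radical at C1, allyl radical C7–C8–C11) | O=[C]C[C@@H](C)[C@@H]1C[C@@H]1[C]1C(=O)OC/C1=C\[C@H](C)CCC=C(C)C | intermediate
16 | tricyclic keto butenolide (C1 ketone; 3R,4S,6S,11S,12R) | O=C1C[C@@H](C)[C@@H]2C[C@@H]2C2=C(COC2=O)[C@@H]1[C@H](C)CCC=C(C)C | intermediate
17 | alcohol (1R,3R,4S,6S,11S,12R) | O[C@@H]1C[C@@H](C)[C@@H]2C[C@@H]2C2=C(COC2=O)[C@@H]1[C@H](C)CCC=C(C)C | intermediate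
18 | acetate (1R,3R,4S,6S,11S,12R) | CC(=O)O[C@@H]1C[C@@H](C)[C@@H]2C[C@@H]2C2=C(COC2=O)[C@@H]1[C@H](C)CCC=C(C)C | intermediate
19 | target hydroperoxide | CC(=O)O[C@@H]1C[C@@H](C)[C@@H]2C[C@@H]2C2=C(COC2=O)[C@@H]1[C@H](C)C/C=C/C(C)(C)OO | target

**Step count**

Total: 14 steps. Longest linear sequence: 12 steps (steps 1–6 and 9–14).

**Steps most likely to fail**

1. Step 11. The irradiation may stop at a photostationary mixture poor in 16. The biradical may lose suprafacial fidelity by rotation about C6–C7, or be diverted by disproportionation to an unsaturated aldehyde, decarbonylation or opening of the cyclopropylcarbinyl radical. The fallback sets out from 14 and comes back at 16, running the same acyl transposition in the ground state as an ionic sequence. NaOMe (1.1 equiv) in THF should open the non-enolisable β-keto lactone by retro-Claisen cleavage of C1–C7 to the sodium dienolate of the seco methyl ester F1. Its γ-carbon C11 then acylates intramolecularly (vinylogous Dieckmann condensation) with loss of methoxide, and the equilibrium is drained by the doubly stabilised enolate of 16. Protonation with AcOH at −78 °C returns 16. In this variant C11 is set by protonation of an epimerisable centre, so the (11S) isomer would have to be secured by kinetic protonation or by separation and re-equilibration of the epimer.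

2. Step 10. The ester tether must reach the disfavoured s-cis ester conformation for 5-exo closure, which slows the cyclisation. The Lewis-acidic indium salt may instead trigger cycloisomerisation of the 1,6-enyne formed by the alkyne and the side-chain alkene. The fallback sets out from 12 (with 7) and comes back at 14, making the C7–C8 bond intermolecularly with a preformed alkenyl metal.
   - Silylation of 12 (TBSCl, imidazole) gives tert-butyl{[(4R)-4,8-dimethylnon-7-en-2-yn-1-yl]oxy}dimethylsilane F2.
   - Syn hydrostannation (Bu3SnH, Pd(PPh3)2Cl2 cat., THF) places tin on the carbon next to CH2O and gives the (E)-alkenylstannane F3.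
   - Tin–lead exchange with Pb(OAc)4 in CHCl3 gives the alkenyllead triacetate F4, used in solution.
   - Reaction of F4 with 7 in CHCl3/pyridine vinylates the β-keto ester with retention of alkene geometry, anti to the cyclopropane CH2, to give the α-alkenyl β-keto ester F5.
   - Bu4NF in THF removes the silyl group and the freed hydroxyl lactonises onto the methyl ester to give 14.

3. Step 12. Hydride delivery on a conformationally mobile eight-membered ring may show poor or reversed facial selectivity, and the basic reagent may epimerise C11. The fallback sets out from 16 and comes back at 18. If reduction (for example NaBH4, CeCl3, MeOH, −40 °C) gives the C1-epimeric alcohol F6, a Mitsunobu reaction with acetic acid (PPh3, DIAD, THF, 0 °C) inverts C1 and installs the acetate in one operation. This gives 18 directly and step 13 is not needed.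

**Further compounds**

F1 | step 11 | sodium dienolate of the seco methyl ester, methyl (3R)-3-{cis-2-[(4Z)-4-((2R)-2,6-dimethylhept-5-en-1-ylidene)-2-oxido-4,5-dihydrofuran-3-yl]cyclopropyl}butanoate sodium salt | [Na+].COC(=O)C[C@@H](C)[C@@H]1C[C@@H]1C1=C([O-])OC/C1=C\[C@H](C)CCC=C(C)C
F2 | step 10 | tert-butyl{[(4R)-4,8-dimethylnon-7-en-2-yn-1-yl]oxy}dimethylsilane | CC(C)(C)[Si](C)(C)OCC#C[C@H](C)CCC=C(C)C
F3 | step 10 | tributyl[(2E,4R)-1-(tert-butyldimethylsilyloxy)-4,8-dimethylnona-2,7-dien-2-yl]stannane | CC(C)(C)[Si](C)(C)OC/C(=C\[C@H](C)CCC=C(C)C)[Sn](CCCC)(CCCC)CCCC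
F4 | step 10 | [(2E,4R)-1-(tert-butyldimethylsilyloxy)-4,8-dimethylnona-2,7-dien-2-yl]lead triacetate | CC(C)(C)[Si](C)(C)OC/C(=C\[C@H](C)CCC=C(C)C)[Pb](OC(C)=O)(OC(C)=O)OC(C)=O
F5 | step 10 | methyl (1S,2R,5R,6S)-2-[(2Z,4R)-1-(tert-butyldimethylsilyloxy)-4,8-dimethylnona-2,7-dien-2-yl]-5-methyl-3-oxobicyclo[4.1.0]heptane-2-carboxylate | O=C1C[C@@H](C)[C@@H]2C[C@@H]2[C@@]1(C(=O)OC)/C(CO[Si](C)(C)C(C)(C)C)=C/[C@H](C)CCC=C(C)C
F6 | step 12 | C1-epimeric alcohol (1S,3R,4S,6S,11S,12R; OH at C1 trans to the side chain) | O[C@H]1C[C@@H](C)[C@@H]2C[C@@H]2C2=C(COC2=O)[C@@H]1[C@H](C)CCC=C(C)C
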